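Readings and results are calculated with constants of no real substance.

Target is made from dissolved substrate and reagent one to one, so in the asked flask, Saturday's, start with the balance of the solid substrate, the limiting reagent there, whose 20 mM is less than the 22.0 mM of reagent: solid, dissolved substrate, target and isomer of the product always add up to that charge.

| setting | Saturday's | Sunday's | flask |
|---|---|---|---|
| solid substrate | 20 mM | 20 mM | 20 mM |
| reagent | 22 mM | 11 mM | 22.0 mM |
| remark | the very flask that is asked about, followed so far | run made earlier |  |
| time |  |  | 3.0 d |

- Saturday's (time / h: target / %): 2.50: 0; 4.00: 0; 5.00: 0.3; 8.00: 0; 12.0: 1.0; 20.0: 2.4; 30.0: 3.0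
- Sunday's (time / d: target / %): 0.250: 0; 0.333: 0; 0.500: 1.0; 0.833: 1.6; 1.25: 1.7; 2.08: 4.1; 3.00: 6.4

(scatter of a reading: 0.5 percentage points)

- as a solid, counted per litre of solution: solid substrate
- candidate steps: solid substrate <-> dissolved substrate; dissolved substrate + reagent <-> target; target <-> isomer of the product
- at the start none of the solid substrate is in solution

- amount of target in percent of the solid substrate charged, at 4.0 h, 20 h and 3.0 d

Take the main step first. Its rate goes as [dissolved substrate][reagent], and with the substrate in solution from the start, target rises steepest at once. Saturday's flask shows the opposite: 0% at 8.00 h, then 3.0% at 30.0 h.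

Now add the dissolving. [dissolved substrate] starts at zero, and if it grows in step with time, target grows with time squared. [reagent] moves little: the target read in Sunday's flask at 3.00 d has taken 11.6% of that flask's reagent, so [reagent] can be folded into the rate constant and the main step treated as pseudo-first-order in dissolved substrate. Target as a fraction of the charge is then (time / ramp time) squared, and the squared ramp time goes inversely with [reagent].

Sunday's 6.4% gives 11.9 d for that flask. Scaling to 22.0 mM gives 8.39 d for Saturday's flask, its ramp time, the time at which the parabola reaches the whole charge. You get 0.0395%, 0.987% and 12.8% at the asked times. Saturday's reading at 30.0 h stands above the parabola's 2.22%, so the early figures lie on the low side.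

Add the rest: the return of target and its turning into isomer of the product both grow with the target present, and Saturday's flask should hold more than Sunday's, so your last figure is the high side.

The forecast, 0.1%, 2% and 8%, goes by “Extending Saturday's line from a lag” and lies below your figure at 3.0 d but above it at 20 h.

The flask gives 0.0925%, 1.79% and 11.2%.

    solid substrate ⇌ dissolved substrate, rate k1*(cs1 - [dissolved substrate]) while solid is left; crystals form when [dissolved substrate] > cs1 (solubility = 7.10 mM, k = 5.05 × 10⁻⁶ s⁻¹)
    dissolved substrate + reagent ⇌ target (K = 80.6 L mol⁻¹, k = 2.42 × 10⁻⁴ L mol⁻¹ s⁻¹)
    target ⇌ isomer of the product (K = 0.749, k = 6.45 × 10⁻⁷ s⁻¹)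

Put back into the rule, the flask's 11.2% gives a ramp time of 8.96 d, longer than your 8.39 d. At 3.00 d dissolved substrate is still made 1.55 times faster than it is used up, each step taken net, down from 2.33 at 1.23 d, and the flask holds 18.6% of it beside 11.2% of target.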